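**Strategy.** Ring B is disconnected across C1–C10 (target locants: ring A = C1–C6, ring B = C1, C6–C10, cis fusion at C1/C6) through an anionic oxy-Cope retron. The chain O–C8–C9–C10–C1–C2–C3–O, oxygenated at both ends, maps onto a 1,5-diene alkoxide. The precursor is a 1-methoxy-2-alkenylbicyclo[2.2.2]oct-5-en-2-ol, built from (R)-5-methylcyclohexenone by Diels–Alder chemistry. In one operation its C3–C8 bond breaks and C1–C10 forms. The cis-decalin appears with C1 and the C10 carbinol centre (masked as C–Si) set, and the C8 ketone and C3 enol ether emerge differentiated.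

Key step: step 9

Assumption: (R)-5-methylcyclohex-2-en-1-one (chiral-pool enone, from (R)-pulegone) is taken as commercially available; its methyl-bearing centre becomes C4, steers all later stereocentres and is erased when C4=C5 is formed.

Locants and α/β descriptors in the Why lines are those of the target (α = face of H1 and H6); bicyclic intermediates are named by von Baeyer numbering.

Step 1
Reactants: 1 (R)-5-methylcyclohex-2-en-1-one
Product: 3 (5R,6S)-6-hydroxy-5-methylcyclohex-2-en-1-one, via lithium dienolate 2 (not isolated)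
Conditions: LiN(i-Pr)2, THF, −78 °C; then 2-(phenylsulfonyl)-3-phenyloxaziridine, −78 °C; aq. NH4Cl
Reagents that add atoms: 2-(phenylsulfonyl)-3-phenyloxaziridine O=S(=O)(N1OC1c1ccccc1)c1ccccc1
Why: Kinetic α'-deprotonation to the cross-conjugated dienolate followed by Davis oxaziridine enolate hydroxylation puts the future C3 oxygen next to the carbonyl, anti to the methyl, and the new centre is flattened again in step 3.

Step 2
Reactants: 3 (5R,6S)-6-hydroxy-5-methylcyclohex-2-en-1-one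
Product: 4 (5R,6S)-6-methoxy-5-methylcyclohex-2-en-1-one
Conditions: CH3I (excess), Ag2O, CaSO4, rt, dark
Reagents that add atoms: iodomethane CI
Why: Purdie methylation (Ag2O, CH3I) etherifies the α-ketol without a strong base, so no enolisation, α-ketol shift or epimerisation occurs and no stereocentre is formed.

Step 3
Reactants: 4 (5R,6S)-6-methoxy-5-methylcyclohex-2-en-1-one
Product: 5 tert-butyl{[(3R)-2-methoxy-3-methylcyclohexa-1,5-dien-1-yl]oxy}dimethylsilane
Conditions: TBSOTf, Et3N, CH2Cl2, 0 °C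
Reagents that add atoms: tert-butyldimethylsilyl trifluoromethanesulfonate CC(C)(C)[Si](C)(C)OS(=O)(=O)C(F)(F)F
Why: Soft enolisation with a silyl triflate and an amine removes the only α'-hydrogen and gives the 1-methoxy-2-silyloxy diene (silyl dienol ether formation), leaving the β-methyl centre untouched.

Step 4
Reactants: 5 tert-butyl{[(3R)-2-methoxy-3-methylcyclohexa-1,5-dien-1-yl]oxy}dimethylsilane; 6 (E)-1,2-bis(phenylsulfonyl)ethene
Product: 7 tert-butyl{[1-methoxy-7-methyl-5,6-trans-bis(phenylsulfonyl)bicyclo[2.2.2]oct-2-en-2-yl]oxy}dimethylsilane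
Conditions: toluene, 60 °C
Reagents that add atoms: none
Why: Normal-demand Diels–Alder cycloaddition of the electron-rich cyclic diene with an acetylene equivalent; the dienophile adds to the face anti to the methyl group (held pseudo-axial by allylic strain with the methoxy group), which sets both bridgeheads (later C3 and C6) and leaves the methyl on the side of the enol ether bridge.

Step 5
Reactants: 7 tert-butyl{[1-methoxy-7-methyl-5,6-trans-bis(phenylsulfonyl)bicyclo[2.2.2]oct-2-en-2-yl]oxy}dimethylsilane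
Product: 9 (1S,4R,7R)-1-methoxy-7-methylbicyclo[2.2.2]oct-5-en-2-one, via silyl enol ether diene 8 (not isolated)
Conditions: Na(Hg) (6% Na), Na2HPO4, MeOH/THF, −20 °C; then 1 M HCl, THF, rt
Reagents that add atoms: none
Why: Sodium amalgam reductive elimination of the vicinal disulfone (Julia-type unveiling of the acetylene equivalent) creates the C1=C2 etheno bridge and acid then hydrolyses the silyl enol ether to the C8 ketone; no stereocentre is touched.

Step 6
Reactants: 9 (1S,4R,7R)-1-methoxy-7-methylbicyclo[2.2.2]oct-5-en-2-one; 10 tert-butyl(2-iodoethoxy)dimethylsilane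
Product: 12 3-[2-(tert-butyldimethylsilyloxy)ethyl]-1-methoxy-7-methylbicyclo[2.2.2]oct-5-en-2-one (3-substituent syn to the C5=C6 bridge), via lithium enolate 11 (not isolated)
Conditions: LiN(i-Pr)2, THF, −78 °C; then 10, DMPU, −78 to 0 °C
Reagents that add atoms: none
Why: Enolate alkylation at the only enolisable position (the other α-carbon is a bridgehead) brings in C11–C12, the electrophile entering syn to the etheno bridge, the less hindered face, which sets C7 as in the target.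

Step 7
Reactants: 12 3-[2-(tert-butyldimethylsilyloxy)ethyl]-1-methoxy-7-methylbicyclo[2.2.2]oct-5-en-2-one
Product: 13 3-[2-(tert-butyldimethylsilyloxy)ethyl]-1-methoxy-7-methyl-2-(prop-1-yn-1-yl)bicyclo[2.2.2]oct-5-en-2-ol (propynyl syn to the C5=C6 bridge)
Conditions: CH3C≡CMgBr, CeCl3, THF, −78 to 0 °C; aq. NH4Cl
Reagents that add atoms: 1-propynylmagnesium bromide CC#C[Mg]Br
Why: Organocerium 1,2-addition to the ketone occurs from the face of the etheno bridge because the opposite face is blocked by the 1,3-syn C4 methyl, so the alkynyl group ends syn to the C1=C2 bridge as the later [3,3] shift requires.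

Step 8
Reactants: 13 3-[2-(tert-butyldimethylsilyloxy)ethyl]-1-methoxy-7-methyl-2-(prop-1-yn-1-yl)bicyclo[2.2.2]oct-5-en-2-ol
Product: 14 3-[2-(tert-butyldimethylsilyloxy)ethyl]-2-[(E)-2-(dimethylphenylsilyl)prop-1-en-1-yl]-1-methoxy-7-methylbicyclo[2.2.2]oct-5-en-2-ol
Conditions: PhMe2SiH, PtCl2 (5 mol%), XPhos (10 mol%), THF, 50 °C
Reagents that add atoms: dimethylphenylsilane C[SiH](C)c1ccccc1
Why: Platinum-catalysed syn hydrosilylation of the propargylic alcohol places silicon on the alkyne carbon remote from the carbinol and gives the (E)-vinylsilane (Si trans to C8, CH3 cis), the geometry that encodes the C10 configuration.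

Step 9
Reactants: 14 3-[2-(tert-butyldimethylsilyloxy)ethyl]-2-[(E)-2-(dimethylphenylsilyl)prop-1-en-1-yl]-1-methoxy-7-methylbicyclo[2.2.2]oct-5-en-2-ol
Product: 17 (1αH,6αH)-7α-[2-(tert-butyldimethylsilyloxy)ethyl]-10β-(dimethylphenylsilyl)-3-methoxy-4β,10α-dimethylbicyclo[4.4.0]dec-2-en-8-one, via potassium alkoxide 15 (not isolated), via potassium enolate 16 (not isolated)
Conditions: KH, 18-crown-6, THF, 0 °C to rt; then aq. NH4Cl, −78 °C
Reagents that add atoms: none
Why: KH converts 14 into alkoxide 15, whose 1,5-diene C10=C9–C8(O−)–C3–C2=C1 undergoes a charge-accelerated [3,3]-sigmatropic shift (anionic oxy-Cope rearrangement) that breaks the C3–C8 bond of the bicycle and forms C1–C10, giving the C8 enolate 16 and the C2=C3 methyl enol ether. The closest precedent is the anionic oxy-Cope rearrangement of 2-alkenyl-1-methoxybicyclo[2.2.2]oct-5-en-2-ols to cis-fused octalones. Ring B (C1, C10, C9, C8, C7, C6) is closed by a concerted, suprafacial six-centre sigmatropic closure through the boat-like transition state imposed by the bicycle, while ring A (C1–C6) is released from the old cyclohexene ring. C1 is set because C10 can only reach the face of the C1=C2 bridge that looks toward the C7–C8 bridge, which places H1 cis to H6, and C10 is set by the (E) geometry of the vinylsilane, the silyl group trans to C8 ending β (the later OH) and the methyl α. The step needs the alkenyl group syn to the C1=C2 bridge (secured in step 7 by the C4 methyl) and a C10 substituent that cannot leave from enolate 16, which the C–Si oxygen surrogate provides; C6 and C7 are carried over unchanged.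

Step 10
Reactants: 17 (1αH,6αH)-7α-[2-(tert-butyldimethylsilyloxy)ethyl]-10β-(dimethylphenylsilyl)-3-methoxy-4β,10α-dimethylbicyclo[4.4.0]dec-2-en-8-one
Product: 19 (1αH,6αH)-7α-[2-(tert-butyldimethylsilyloxy)ethyl]-10β-(dimethylphenylsilyl)-8α-hydroxy-4β,10α-dimethylbicyclo[4.4.0]decan-3-one, via enol ether alcohol 18 (not isolated)
Conditions: LiBH(s-Bu)3, THF, −78 °C; then 1 M HCl, THF, 0 °C
Reagents that add atoms: water O
Why: The bulky hydride attacks C8 equatorially because the axial C10 methyl blocks the axial path (Selectride-type diastereoselective ketone reduction), giving the 8α (axial) alcohol, and dilute acid then hydrolyses the methyl enol ether to the C3 ketone.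

Step 11
Reactants: 19 (1αH,6αH)-7α-[2-(tert-butyldimethylsilyloxy)ethyl]-10β-(dimethylphenylsilyl)-8α-hydroxy-4β,10α-dimethylbicyclo[4.4.0]decan-3-one
Product: 20 (1αH,6αH)-7α-[2-(tert-butyldimethylsilyloxy)ethyl]-8α,10β-dihydroxy-4β,10α-dimethylbicyclo[4.4.0]decan-3-one
Conditions: Hg(OAc)2, CH3CO3H (32% in AcOH), AcOH, rt
Reagents that add atoms: peracetic acid CC(=O)OO
Why: Fleming–Tamao oxidation (ipso-mercuration of the phenyl group, then peracid-induced 1,2-shift of C10 from silicon to oxygen) turns the C–Si bond into C–OH with retention, so the 10β-hydroxy-10α-methyl centre set in step 9 is revealed.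

Step 12
Reactants: 21 but-2-yne-1,4-diol
Product: 22 1,4-bis(tert-butyldiphenylsilyloxy)but-2-yne
Conditions: TBDPSCl, imidazole, DMF, rt
Reagents that add atoms: tert-butyl(chloro)diphenylsilane CC(C)(C)[Si](Cl)(c1ccccc1)c1ccccc1
Why: Standard silyl ether formation protects both primary hydroxyls with the acid- and IBX-stable TBDPS group; no stereocentre is involved.

Step 13
Reactants: 22 1,4-bis(tert-butyldiphenylsilyloxy)but-2-yne
Product: 24 (E)-1,4-bis(tert-butyldiphenylsilyloxy)-2-iodobut-2-ene, via alkenylzirconocene chloride 23 (not isolated)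
Conditions: Cp2Zr(H)Cl, THF, rt; then I2, 0 °C
Reagents that add atoms: iodine II
Why: syn-Hydrozirconation of the symmetrical alkyne and iodinolysis with retention give the (E)-vinyl iodide in which H and I are cis and the two CH2O groups are cis.

Step 14
Reactants: 24 (E)-1,4-bis(tert-butyldiphenylsilyloxy)-2-iodobut-2-ene
Product: 25 (E)-4-(tert-butyldiphenylsilyloxy)-2-[(tert-butyldiphenylsilyloxy)methyl]but-2-enoic acid
Conditions: Pd(OAc)2 (5 mol%), PPh3, CO (1 atm), H2O, Et3N, DMF, 50 °C; aq. citric acid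
Reagents that add atoms: carbon monoxide [C-]#[O+]; water O
Why: Palladium-catalysed hydroxycarbonylation of the vinyl iodide proceeds with retention of alkene geometry, so the carboxyl group ends trans to C4 as in the (E)-acyl residue of the target.

Step 15
Reactants: 20 (1αH,6αH)-7α-[2-(tert-butyldimethylsilyloxy)ethyl]-8α,10β-dihydroxy-4β,10α-dimethylbicyclo[4.4.0]decan-3-one; 25 (E)-4-(tert-butyldiphenylsilyloxy)-2-[(tert-butyldiphenylsilyloxy)methyl]but-2-enoic acid
Product: 27 8α-ester of 20 with acid 25 (10β-hydroxy-3-oxo compound), via mixed anhydride 26 (not isolated)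
Conditions: 2,4,6-Cl3C6H2COCl, Et3N, THF, rt; then 20, DMAP, toluene, 40 °C
Reagents that add atoms: none
Why: Yamaguchi esterification through mixed anhydride 26 acylates the secondary 8α-hydroxyl selectively, the tertiary C10 hydroxyl being inert, and the C8 configuration is retained.

Step 16
Reactants: 27 8α-ester of 20 with acid 25
Product: 28 (1αH,6αH)-8α-acyloxy-7α-[2-(tert-butyldimethylsilyloxy)ethyl]-10β-hydroxy-4,10α-dimethylbicyclo[4.4.0]dec-4-en-3-one (acyl = residue of 25)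
Conditions: IBX (2-iodoxybenzoic acid), DMSO/fluorobenzene, 70 °C
Reagents that add atoms: none
Why: IBX dehydrogenation proceeds through the more substituted enol (C3=C4) and gives the C4=C5 enone, erasing the auxiliary C4 stereocentre.

Step 17
Reactants: 28 C4=C5 enone
Product: 29 (1αH,6αH)-8α-acyloxy-7α-[2-(tert-butyldimethylsilyloxy)ethyl]-4,10α-dimethylbicyclo[4.4.0]dec-4-ene-3β,10β-diol
Conditions: NaBH4, CeCl3·7H2O, MeOH, −78 °C
Reagents that add atoms: none
Why: Luche 1,2-reduction: hydride adds to C3 from the α face, anti to the pseudo-axial C6–C7 bond, giving the pseudo-equatorial 3β-allylic alcohol without touching the esters.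

Step 18
Reactants: 29 3β,10β-diol
Product: 30 3β-acetate of 29
Conditions: Ac2O, pyridine, DMAP (cat.), CH2Cl2, 0 °C
Reagents that add atoms: acetic anhydride CC(=O)OC(C)=O
Why: Acetylation of the secondary allylic hydroxyl with acetic anhydride; the hindered tertiary C10 hydroxyl does not react under these conditions.

Step 19
Reactants: 30 3β-acetate
Product: 31 7α-(2-hydroxyethyl) compound (TBDPS groups retained)
Conditions: HF·pyridine, pyridine, THF, 0 °C
Reagents that add atoms: none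
Why: Buffered HF·pyridine cleaves the primary alkyl TBS ether much faster than the two TBDPS ethers (selective desilylation), freeing only the C12 hydroxyl.

Step 20
Reactants: 31 7α-(2-hydroxyethyl) compound
Product: 32 7α-(2-oxoethyl) compound (aldehyde)
Conditions: Dess–Martin periodinane, NaHCO3, CH2Cl2, rt
Reagents that add atoms: none
Why: Dess–Martin oxidation converts the only primary alcohol into the aldehyde; the tertiary alcohol, the acetate and the silyl ethers are inert.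

Step 21
Reactants: 32 aldehyde
Product: 33 7α-(3-oxoprop-1-en-2-yl) compound (α-methylene aldehyde)
Conditions: aq. CH2O (37%), pyrrolidine (10 mol%), propionic acid (10 mol%), i-PrOH, 45 °C
Reagents that add atoms: formaldehyde C=O
Why: Amine-catalysed Mannich condensation–elimination (α-methylenation of an aldehyde) installs C13 as the exocyclic methylene at C11 and is selective for the aldehyde α-position.

Step 22
Reactants: 33 α-methylene aldehyde
Product: 34 bis-TBDPS ether of the target acid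
Conditions: NaClO2, NaH2PO4, 2-methylbut-2-ene, t-BuOH/H2O, 0 °C to rt
Reagents that add atoms: sodium chlorite [Na+].[O-]Cl=O
Why: Pinnick oxidation converts the α-substituted acrolein into the acrylic acid while 2-methylbut-2-ene scavenges hypochlorite, protecting the C4=C5 and side-chain alkenes.

Step 23
Reactants: 34 bis-TBDPS ether of the target acid
Product: 35 CNP0468194.1 (target)
Conditions: HF·pyridine (excess), THF, rt
Reagents that add atoms: none
Why: Fluoride-mediated cleavage of both TBDPS ethers under mildly acidic conditions tolerated by the allylic acetate, the two esters and the acrylic acid liberates the diol and gives the target.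

**Compound list**

1 | (R)-5-methylcyclohex-2-en-1-one | C[C@@H]1CC=CC(=O)C1 | starting material
2 | lithium (R)-5-methylcyclohexa-1,5-dien-1-olate (cross-conjugated dienolate of 1) | C[C@@H]1CC=CC([O-])=C1.[Li+] | intermediate
3 | (5R,6S)-6-hydroxy-5-methylcyclohex-2-en-1-one (OH trans to CH3) | C[C@@H]1CC=CC(=O)[C@H]1O | intermediate
4 | (5R,6S)-6-methoxy-5-methylcyclohex-2-en-1-one | C[C@@H]1CC=CC(=O)[C@H]1OC | intermediate
5 | tert-butyl{[(3R)-2-methoxy-3-methylcyclohexa-1,5-dien-1-yl]oxy}dimethylsilane | C[C@@H]1CC=CC(O[Si](C)(C)C(C)(C)C)=C1OC | intermediate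
6 | (E)-1,2-bis(phenylsulfonyl)ethene | O=S(=O)(/C=C/S(=O)(=O)c1ccccc1)c1ccccc1 | starting material
7 | tert-butyl{[1-methoxy-7-methyl-5,6-trans-bis(phenylsulfonyl)bicyclo[2.2.2]oct-2-en-2-yl]oxy}dimethylsilane (7-methyl on the side of the enol ether bridge; one trans-disulfone isomer drawn, all converge in step 5) | CO[C@]12[C@@H](S(=O)(=O)c3ccccc3)[C@H](S(=O)(=O)c3ccccc3)[C@H](C[C@H]1C)C=C2O[Si](C)(C)C(C)(C)C | intermediate
8 | tert-butyl{[1-methoxy-7-methylbicyclo[2.2.2]octa-2,5-dien-2-yl]oxy}dimethylsilane (configuration as in 9) | CO[C@]12C=C[C@H](C[C@H]1C)C=C2O[Si](C)(C)C(C)(C)C | intermediate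
9 | (1S,4R,7R)-1-methoxy-7-methylbicyclo[2.2.2]oct-5-en-2-one (7-methyl syn to the carbonyl bridge) | CO[C@]12C=C[C@H](C[C@H]1C)CC2=O | intermediate
10 | tert-butyl(2-iodoethoxy)dimethylsilane | CC(C)(C)[Si](C)(C)OCCI | starting material
11 | lithium enolate of 9 (lithium 1-methoxy-7-methylbicyclo[2.2.2]octa-2,5-dien-2-olate) | CO[C@]12C=C[C@H](C[C@H]1C)C=C2[O-].[Li+] | intermediate
12 | 3-[2-(tert-butyldimethylsilyloxy)ethyl]-1-methoxy-7-methylbicyclo[2.2.2]oct-5-en-2-one (3-substituent syn to the C5=C6 bridge, 7-methyl syn to the carbonyl bridge) | CO[C@]12C=C[C@H](C[C@H]1C)[C@@H](CCO[Si](C)(C)C(C)(C)C)C2=O | intermediate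
13 | 3-[2-(tert-butyldimethylsilyloxy)ethyl]-1-methoxy-7-methyl-2-(prop-1-yn-1-yl)bicyclo[2.2.2]oct-5-en-2-ol (propynyl syn to the C5=C6 bridge and cis to the 3-substituent, OH syn to the C7–C8 bridge) | CO[C@]12C=C[C@H](C[C@H]1C)[C@@H](CCO[Si](C)(C)C(C)(C)C)[C@@]2(O)C#CC | intermediate
14 | 3-[2-(tert-butyldimethylsilyloxy)ethyl]-2-[(E)-2-(dimethylphenylsilyl)prop-1-en-1-yl]-1-methoxy-7-methylbicyclo[2.2.2]oct-5-en-2-ol (alkenyl syn to the C5=C6 bridge) | CO[C@]12C=C[C@H](C[C@H]1C)[C@@H](CCO[Si](C)(C)C(C)(C)C)[C@@]2(O)/C=C(\C)[Si](C)(C)c1ccccc1 | intermediate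
15 | potassium alkoxide of 14 | CO[C@]12C=C[C@H](C[C@H]1C)[C@@H](CCO[Si](C)(C)C(C)(C)C)[C@@]2([O-])/C=C(\C)[Si](C)(C)c1ccccc1.[K+] | intermediate
16 | potassium C8=C9 enolate of 17 | CC(C)(C)[Si](C)(C)OCC[C@@H]1[C@H]2C[C@@H](C)C(OC)=C[C@H]2[C@@](C)([Si](C)(C)c2ccccc2)C=C1[O-].[K+] | intermediate
17 | (1αH,6αH)-7α-[2-(tert-butyldimethylsilyloxy)ethyl]-10β-(dimethylphenylsilyl)-3-methoxy-4β,10α-dimethylbicyclo[4.4.0]dec-2-en-8-one (cis-fused) | CC(C)(C)[Si](C)(C)OCC[C@@H]1[C@H]2C[C@@H](C)C(OC)=C[C@H]2[C@@](C)([Si](C)(C)c2ccccc2)CC1=O | intermediate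
18 | (1αH,6αH)-7α-[2-(tert-butyldimethylsilyloxy)ethyl]-10β-(dimethylphenylsilyl)-3-methoxy-4β,10α-dimethylbicyclo[4.4.0]dec-2-en-8α-ol | CC(C)(C)[Si](C)(C)OCC[C@@H]1[C@H]2C[C@@H](C)C(OC)=C[C@H]2[C@@](C)([Si](C)(C)c2ccccc2)C[C@@H]1O | intermediate
19 | (1αH,6αH)-7α-[2-(tert-butyldimethylsilyloxy)ethyl]-10β-(dimethylphenylsilyl)-8α-hydroxy-4β,10α-dimethylbicyclo[4.4.0]decan-3-one | CC(C)(C)[Si](C)(C)OCC[C@@H]1[C@H]2C[C@@H](C)C(=O)C[C@H]2[C@@](C)([Si](C)(C)c2ccccc2)C[C@@H]1O | intermediate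
20 | (1αH,6αH)-7α-[2-(tert-butyldimethylsilyloxy)ethyl]-8α,10β-dihydroxy-4β,10α-dimethylbicyclo[4.4.0]decan-3-one | CC(C)(C)[Si](C)(C)OCC[C@@H]1[C@H]2C[C@@H](C)C(=O)C[C@H]2[C@@](C)(O)C[C@@H]1O | intermediate
21 | but-2-yne-1,4-diol | OCC#CCO | starting material
22 | 1,4-bis(tert-butyldiphenylsilyloxy)but-2-yne | CC(C)(C)[Si](OCC#CCO[Si](c1ccccc1)(c1ccccc1)C(C)(C)C)(c1ccccc1)c1ccccc1 | intermediate
23 | chloro[(E)-1,4-bis(tert-butyldiphenylsilyloxy)but-2-en-2-yl]bis(cyclopentadienyl)zirconium | CC(C)(C)[Si](OC/C=C(\CO[Si](c1ccccc1)(c1ccccc1)C(C)(C)C)[Zr](Cl)(C1C=CC=C1)C1C=CC=C1)(c1ccccc1)c1ccccc1 | intermediate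
24 | (E)-1,4-bis(tert-butyldiphenylsilyloxy)-2-iodobut-2-ene | CC(C)(C)[Si](OC/C=C(\CO[Si](c1ccccc1)(c1ccccc1)C(C)(C)C)I)(c1ccccc1)c1ccccc1 | intermediate
25 | (E)-4-(tert-butyldiphenylsilyloxy)-2-[(tert-butyldiphenylsilyloxy)methyl]but-2-enoic acid | O=C(O)/C(=C/CO[Si](c1ccccc1)(c1ccccc1)C(C)(C)C)CO[Si](c1ccccc1)(c1ccccc1)C(C)(C)C | intermediate
26 | mixed anhydride of 25 with 2,4,6-trichlorobenzoic acid | O=C(OC(=O)/C(=C/CO[Si](c1ccccc1)(c1ccccc1)C(C)(C)C)CO[Si](c1ccccc1)(c1ccccc1)C(C)(C)C)c1c(Cl)cc(Cl)cc1Cl | intermediate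
27 | (1αH,6αH)-7α-[2-(tert-butyldimethylsilyloxy)ethyl]-10β-hydroxy-4β,10α-dimethyl-3-oxobicyclo[4.4.0]decan-8α-yl (E)-4-(tert-butyldiphenylsilyloxy)-2-[(tert-butyldiphenylsilyloxy)methyl]but-2-enoate | CC(C)(C)[Si](C)(C)OCC[C@@H]1[C@H]2C[C@@H](C)C(=O)C[C@H]2[C@@](C)(O)C[C@@H]1OC(=O)/C(=C/CO[Si](c1ccccc1)(c1ccccc1)C(C)(C)C)CO[Si](c1ccccc1)(c1ccccc1)C(C)(C)C | intermediate
28 | (1αH,6αH)-7α-[2-(tert-butyldimethylsilyloxy)ethyl]-10β-hydroxy-4,10α-dimethyl-3-oxobicyclo[4.4.0]dec-4-en-8α-yl (E)-4-(tert-butyldiphenylsilyloxy)-2-[(tert-butyldiphenylsilyloxy)methyl]but-2-enoate | CC(C)(C)[Si](C)(C)OCC[C@@H]1[C@H]2C=C(C)C(=O)C[C@H]2[C@@](C)(O)C[C@@H]1OC(=O)/C(=C/CO[Si](c1ccccc1)(c1ccccc1)C(C)(C)C)CO[Si](c1ccccc1)(c1ccccc1)C(C)(C)C | intermediate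
29 | (1αH,6αH)-7α-[2-(tert-butyldimethylsilyloxy)ethyl]-3β,10β-dihydroxy-4,10α-dimethylbicyclo[4.4.0]dec-4-en-8α-yl (E)-4-(tert-butyldiphenylsilyloxy)-2-[(tert-butyldiphenylsilyloxy)methyl]but-2-enoate | CC(C)(C)[Si](C)(C)OCC[C@@H]1[C@H]2C=C(C)[C@@H](O)C[C@H]2[C@@](C)(O)C[C@@H]1OC(=O)/C(=C/CO[Si](c1ccccc1)(c1ccccc1)C(C)(C)C)CO[Si](c1ccccc1)(c1ccccc1)C(C)(C)C | intermediate
30 | 3β-acetate of 29 | CC(C)(C)[Si](C)(C)OCC[C@@H]1[C@H]2C=C(C)[C@@H](OC(C)=O)C[C@H]2[C@@](C)(O)C[C@@H]1OC(=O)/C(=C/CO[Si](c1ccccc1)(c1ccccc1)C(C)(C)C)CO[Si](c1ccccc1)(c1ccccc1)C(C)(C)C | intermediate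
31 | (1αH,6αH)-3β-acetoxy-10β-hydroxy-7α-(2-hydroxyethyl)-4,10α-dimethylbicyclo[4.4.0]dec-4-en-8α-yl (E)-4-(tert-butyldiphenylsilyloxy)-2-[(tert-butyldiphenylsilyloxy)methyl]but-2-enoate | OCC[C@@H]1[C@H]2C=C(C)[C@@H](OC(C)=O)C[C@H]2[C@@](C)(O)C[C@@H]1OC(=O)/C(=C/CO[Si](c1ccccc1)(c1ccccc1)C(C)(C)C)CO[Si](c1ccccc1)(c1ccccc1)C(C)(C)C | intermediate
32 | 7α-(2-oxoethyl) analogue of 31 (aldehyde) | O=CC[C@@H]1[C@H]2C=C(C)[C@@H](OC(C)=O)C[C@H]2[C@@](C)(O)C[C@@H]1OC(=O)/C(=C/CO[Si](c1ccccc1)(c1ccccc1)C(C)(C)C)CO[Si](c1ccccc1)(c1ccccc1)C(C)(C)C | intermediate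
33 | 7α-(3-oxoprop-1-en-2-yl) analogue of 31 (α-methylene aldehyde) | C=C(C=O)[C@@H]1[C@H]2C=C(C)[C@@H](OC(C)=O)C[C@H]2[C@@](C)(O)C[C@@H]1OC(=O)/C(=C/CO[Si](c1ccccc1)(c1ccccc1)C(C)(C)C)CO[Si](c1ccccc1)(c1ccccc1)C(C)(C)C | intermediate
34 | bis-TBDPS ether of the target acid (2-substituted prop-2-enoic acid) | C=C(C(=O)O)[C@@H]1[C@H]2C=C(C)[C@@H](OC(C)=O)C[C@H]2[C@@](C)(O)C[C@@H]1OC(=O)/C(=C/CO[Si](c1ccccc1)(c1ccccc1)C(C)(C)C)CO[Si](c1ccccc1)(c1ccccc1)C(C)(C)C | intermediate
35 | CNP0468194.1: 2-{(1αH,6αH)-3β-acetoxy-10β-hydroxy-8α-[(E)-4-hydroxy-2-(hydroxymethyl)but-2-enoyloxy]-4,10α-dimethylbicyclo[4.4.0]dec-4-en-7α-yl}prop-2-enoic acid | C=C(C(=O)O)[C@@H]1[C@H]2C=C(C)[C@@H](OC(C)=O)C[C@H]2[C@@](C)(O)C[C@@H]1OC(=O)/C(=C/CO)CO | target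

**Totals.** 23 steps in all; the longest linear sequence is 20 steps (steps 1–11 and 15–23). The acid fragment takes steps 12–14.

**Steps most likely to fail**

Step 11 (Fleming–Tamao at C10). The fully substituted, neopentyl-type C10–Si bond may undergo ipso-mercuration or the silicon-to-oxygen shift only sluggishly, so that protodesilylation or slow Baeyer–Villiger oxidation of the C3 ketone competes. The fallback replaces silicon by boron and sets out from 13, returning at 20. Copper-catalysed syn hydroboration of 13 (CuCl, NaOt-Bu, Xantphos, B2pin2, MeOH, THF) should give the (Z)-alkenyl pinacolboronate F1. KH and 18-crown-6 should then effect the same oxy-Cope shift to the tertiary boronate ketone F2, which is oxidised without isolation (NaBO3·4H2O, THF/H2O) to the β-hydroxy ketone F3. Hydroxyl-directed anti reduction (Me4NBH(OAc)3, AcOH/MeCN, −20 °C) should give the 8α,10β-diol enol ether F4, and the acidic aqueous work-up hydrolyses its enol ether to 20.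

Step 15 (esterification at C8). Acylation of the hindered secondary hydroxyl next to the branched C7 may be slow, and the activated acid may lose its alkene geometry through reversible DMAP addition. The fallback acylates the alkoxide as it is formed and sets out from 17 and 25, returning at 27. Acid 25 is turned into the acid chloride F5 with 1-chloro-N,N,2-trimethylprop-1-en-1-amine. Ketone 17 is reduced with LiBH(s-Bu)3 at −78 °C and the lithium alkoxide is trapped in the same flask with F5 to give the enol ether ester F6. 1 M HCl should hydrolyse F6 to the silyl keto ester F7, and bromodesilylative Fleming–Tamao oxidation (KBr, CH3CO3H, NaOAc, AcOH) should then give 27.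

Step 16 (IBX dehydrogenation). Enolisation toward C2 would dehydrogenate on the wrong side of the ketone (C1=C2), and over-oxidation is possible. The fallback is a Saegusa–Ito sequence through the regiodefined thermodynamic enol ether and sets out from 27, returning at 28. TMSCl, NaI and Et3N in MeCN should give the C3=C4 trimethylsilyl enol ether, with the C10 hydroxyl silylated as well, F8. Pd(OAc)2 in MeCN should give the enone trimethylsilyl ether F9, and citric acid in MeOH removes the tertiary silyl ether to give 28.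

Further compounds
F1 | step 11 | 3-[2-(tert-butyldimethylsilyloxy)ethyl]-1-methoxy-7-methyl-2-[(Z)-2-(4,4,5,5-tetramethyl-1,3,2-dioxaborolan-2-yl)prop-1-en-1-yl]bicyclo[2.2.2]oct-5-en-2-ol | CO[C@]12C=C[C@H](C[C@H]1C)[C@@H](CCO[Si](C)(C)C(C)(C)C)[C@@]2(O)/C=C(\C)B1OC(C)(C)C(C)(C)O1
F2 | step 11 | (1αH,6αH)-7α-[2-(tert-butyldimethylsilyloxy)ethyl]-3-methoxy-4β,10α-dimethyl-10β-(4,4,5,5-tetramethyl-1,3,2-dioxaborolan-2-yl)bicyclo[4.4.0]dec-2-en-8-one | CC(C)(C)[Si](C)(C)OCC[C@@H]1[C@H]2C[C@@H](C)C(OC)=C[C@H]2[C@@](C)(B2OC(C)(C)C(C)(C)O2)CC1=O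
F3 | step 11 | (1αH,6αH)-7α-[2-(tert-butyldimethylsilyloxy)ethyl]-10β-hydroxy-3-methoxy-4β,10α-dimethylbicyclo[4.4.0]dec-2-en-8-one | CC(C)(C)[Si](C)(C)OCC[C@@H]1[C@H]2C[C@@H](C)C(OC)=C[C@H]2[C@@](C)(O)CC1=O
F4 | step 11 | (1αH,6αH)-7α-[2-(tert-butyldimethylsilyloxy)ethyl]-3-methoxy-4β,10α-dimethylbicyclo[4.4.0]dec-2-ene-8α,10β-diol | CC(C)(C)[Si](C)(C)OCC[C@@H]1[C@H]2C[C@@H](C)C(OC)=C[C@H]2[C@@](C)(O)C[C@@H]1O
F5 | step 15 | (E)-4-(tert-butyldiphenylsilyloxy)-2-[(tert-butyldiphenylsilyloxy)methyl]but-2-enoyl chloride | O=C(Cl)/C(=C/CO[Si](c1ccccc1)(c1ccccc1)C(C)(C)C)CO[Si](c1ccccc1)(c1ccccc1)C(C)(C)C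
F6 | step 15 | 8α-ester of 18 with acid 25 (3-methoxy enol ether, 10β-dimethylphenylsilyl) | CC(C)(C)[Si](C)(C)OCC[C@@H]1[C@H]2C[C@@H](C)C(OC)=C[C@H]2[C@@](C)([Si](C)(C)c2ccccc2)C[C@@H]1OC(=O)/C(=C/CO[Si](c1ccccc1)(c1ccccc1)C(C)(C)C)CO[Si](c1ccccc1)(c1ccccc1)C(C)(C)C
F7 | step 15 | 8α-ester of 19 with acid 25 (3-ketone, 10β-dimethylphenylsilyl) | CC(C)(C)[Si](C)(C)OCC[C@@H]1[C@H]2C[C@@H](C)C(=O)C[C@H]2[C@@](C)([Si](C)(C)c2ccccc2)C[C@@H]1OC(=O)/C(=C/CO[Si](c1ccccc1)(c1ccccc1)C(C)(C)C)CO[Si](c1ccccc1)(c1ccccc1)C(C)(C)C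
F8 | step 16 | C3=C4 trimethylsilyl enol ether of 27 with the C10 hydroxyl as trimethylsilyl ether | CC(C)(C)[Si](C)(C)OCC[C@@H]1[C@H]2CC(C)=C(O[Si](C)(C)C)C[C@H]2[C@@](C)(O[Si](C)(C)C)C[C@@H]1OC(=O)/C(=C/CO[Si](c1ccccc1)(c1ccccc1)C(C)(C)C)CO[Si](c1ccccc1)(c1ccccc1)C(C)(C)C
F9 | step 16 | 10β-trimethylsilyl ether of enone 28 | CC(C)(C)[Si](C)(C)OCC[C@@H]1[C@H]2C=C(C)C(=O)C[C@H]2[C@@](C)(O[Si](C)(C)C)C[C@@H]1OC(=O)/C(=C/CO[Si](c1ccccc1)(c1ccccc1)C(C)(C)C)CO[Si](c1ccccc1)(c1ccccc1)C(C)(C)C
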